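Compound numbers used throughout: 1 3,5-bis(benzyloxy)phenol; 2 benzyl bromide; 3 1,3,5-tris(benzyloxy)benzene; 4 its 2,4-dibromide; 5 the 2,4-dimethoxy compound; 6 the ring A iodide; 7 1-(benzyloxy)-4-ethynylbenzene; 8 carbon monoxide; 9 the ynone; 10 the 3-iodoflavone; 11 the tri-O-benzyl trimethoxyflavone; 12 the target.

## Analysis of the target

The target 12 is a flavone, 5,7-dihydroxy-2-(4-hydroxyphenyl)-3,6,8-trimethoxy-4H-chromen-4-one: a benzo ring A (C4a, C5 to C8, C8a) fused to the pyranone ring C (O1, C2, C3, C4), with the 4-hydroxyphenyl ring B on C2. It has no stereocentre, so the problem is purely regiochemical: six oxygen substituents must be placed and sorted into three free hydroxyls (C5, C7, C4') and three methyl ethers (C3, C6, C8). Ring A is fully substituted: C5, C6, C7, C8 and C8a (through O1) all carry oxygen, and the sixth carbon, C4a, carries the carbonyl carbon C4 and sits between two oxygenated carbons. The free polyphenol is electron-rich and oxidises easily in base and air, and the pyranone accepts hard nucleophiles at C2 with ring opening, so the phenols are kept masked to the end and strong nucleophiles are used sparingly once ring C exists. The hard points are the carbon–carbon bond at the crowded C4a, where acylation of a pentaalkoxybenzene would be slow and would need Lewis acids, and the methoxy group at C3, which has to be set without touching the three future hydroxyls. The strategy rests on two features. With O1 and the C5 oxygen both masked as benzyl ethers, ring A has a mirror plane through C4a and C7, so it derives from a threefold-symmetric tribenzyl ether of the phloroglucinol type. And C4 is a single carbon between C4a and C3, so it can be brought in as carbon monoxide (8) between an aryl iodide at C4a and an alkyne that already holds C3, C2 and ring B.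

## Retrosynthetic reasoning

**12 to 11.** The three O–CH2Ph bonds at C5, C7 and C4' are cut last in the forward sense. This leads back to 11, where the three methoxy groups are already in place. Benzyl is chosen because hydrogenolysis leaves methyl ethers and the pyranone alone, and because a benzyl ether can also serve as the source of O1 in the ring closure below.

**11 to 10.** The C3–OMe bond is cut. C3 is the only oxygenated carbon with no phenol-type precursor in this plan, so it is given a leaving group: 10 carries iodine at C3. The forward step must exchange an alkenyl iodide next to a carbonyl for a methoxy group under copper catalysis without opening ring C.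

**10 to 9.** O1–C2 and C3–I are cut together, which opens ring C and gives the ynone 9. There C2 and C3 are joined by a triple bond and O1 is still one of two benzyloxy groups ortho to the ketone. In the forward direction electrophilic iodine on the alkyne triggers attack by that oxygen. The two ortho oxygens of 9 are equivalent, so only one closure is possible, and the iodine lands on the carbon that needs the methoxy group.

**9 to 6, 7 and 8.** C4a–C4 and C4–C3 are cut, on either side of the carbonyl carbon. C4 then becomes carbon monoxide 8, ring A becomes the aryl iodide 6, and C3, C2 and ring B arrive as the purchased alkyne 7. Cutting only C4a–C4 would demand acylation of a hexasubstituted arene, and cutting only C4–C3 would need a benzoic acid derivative of that same ring. The two-bond cut asks ring A for nothing more than a halogen at C4a and makes the route convergent.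

**6 to 5.** The C–I bond is cut. 5 has a single open ring position, so the iodination cannot give isomers.

**5 to 4.** The two C–OMe bonds of ring A are cut to C–Br bonds. The forward reaction is a double copper-mediated replacement of bromine by methoxy, which places the future C6 and C8 substituents.

**4 to 3, then to 1 and 2.** The two C–Br bonds are cut, which returns the threefold-symmetric triether 3; any two of its three equivalent positions give the same dibromide. One O–benzyl bond of 3 is then cut, leading to the purchased phenol 1, which already carries the other two benzyl ethers, and to benzyl bromide 2. Only one phenoxide then has to be alkylated, so the C-alkylation that troubles arenes with several free hydroxyls does not arise.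

## Alternatives that were turned down

Alternative 1: ring A is built last from a four-carbon unit; the cuts are C8–C8a and C4a–C5.
- Forward key step: the cyclobutenone A2, which carries the pyranone (with ring B and the C3 methoxy group) on its carbinol carbon, is heated. The four-membered ring opens to a vinylketene, the ketene carbon closes onto the C–H carbon of the pyranone next to O1 (C8–C8a), and tautomerisation gives the hydroquinone A1 with OMe at C6 and O-isopropyl at C7.
- For: the crowded benzene ring is made from non-aromatic carbons, every oxygen is fixed by connectivity, and no substitution on a hindered arene is needed. The C5 hydroxyl of A1 is hydrogen-bonded to the carbonyl, so the C8 hydroxyl could be methylated selectively.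
- Against: A2 requires a C-metallated pyranone, itself a conjugate acceptor, to add to one particular carbonyl of a cyclobutenedione whose two alkoxy groups differ only as methyl and isopropyl. Poor discrimination would give the 6/7-transposed isomer. Closure of a ketene onto a pyranone double bond is less secure than onto a benzene ring. A1 is an air-sensitive hydroquinone. Three more operations follow (methylation at O8, loss of isopropyl, loss of benzyl), and the pyranone fragment needs its own synthesis.
- Comparison: this route is stronger in that it needs no copper-mediated C–O bond formation. The chosen route offers instead a ring A precursor in four operations from 1 by symmetry, and a union with a purchased alkyne.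

Alternative 2: ring C is made by enlarging a five-membered ring.
- Forward key step: the (Z)-aurone A5 is brominated across its exocyclic double bond to the dibromide A4. Alcoholic alkali opens the furanone at the brominated C2 and the freed phenoxide displaces the benzylic bromide, forming C3–O and O1–C2 and giving the flavonol A3.
- For: the C3 oxygen is delivered directly as a hydroxyl. In A3 it is the only free one, so methylation to 11 is trivial. On this point the alternative is stronger than the chosen route, which relies on a C–O coupling at C3.
- Against: A5 needs a benzofuranone on the same pentaoxygenated ring, which means a C-acylation at the hindered position and one phenol set apart from two benzyl ethers, so the symmetry is broken early. Halogen addition competes with bromination of the alkoxy-activated ring B. The 4-alkoxy group makes the benzylic bromide of A4 ionise easily, which favours solvolysis or return to A5 over ring expansion. The sequence is also longer (benzofuranone, condensation, bromination, rearrangement, methylation, hydrogenolysis).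
- Comparison: the chosen route keeps ring A symmetric up to the ring closure and forms ring C under non-basic conditions.

Alternative 3: ring C is made in one thermal step.
- Forward key step: the free triol A7 and the α-methoxy β-ketoester A8 are heated without solvent. C-acylation forms C4–C4a and cyclodehydration forms O1–C2, giving A6, which needs only hydrogenolysis to reach 12.
- For: it is the shortest route. A7 would come from 5 by hydrogenolysis, its symmetry allows only one product, and the C3 methoxy group is already in A8. On step count this alternative is clearly stronger.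
- Against: the key step runs above 200 °C on a very electron-rich, oxidation-prone triol. The aryl benzyl ether of A8 is not safe at that temperature. The α-methoxy group slows formation of the acylketene on which this condensation depends. Attack of the arene on the ketone instead of the ester carbonyl would give a coumarin.
- Comparison: the chosen route is two to three steps longer, but each bond is formed under mild conditions by a mechanism that allows only one regiochemical outcome, and every intermediate is a stable, fully protected compound.

Key step: step 5

Remark on the chemistry: 12 has no stereocentre, so configuration matters only for a few fallback and alternative compounds; 1, 2, 7 and 8 are taken as purchased.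

## Route

Step 1
Reactants: 1 3,5-bis(benzyloxy)phenol; 2 benzyl bromide
Product: 3 1,3,5-tris(benzyloxy)benzene
Conditions: 2 (1.1 equiv), K2CO3 (1.5 equiv), DMF, rt
Reagents that add atoms: none
Why: Williamson ether synthesis; K2CO3 forms the single phenoxide of 1, which displaces bromide from 2 at oxygen. Only one hydroxyl has to be alkylated, and a polar aprotic solvent with a carbonate base favours O- over C-benzylation of this dialkoxyphenoxide.

Step 2
Reactants: 3 1,3,5-tris(benzyloxy)benzene
Product: 4 1,3,5-tris(benzyloxy)-2,4-dibromobenzene
Conditions: NBS (2.05 equiv), MeCN/CH2Cl2, 0 °C, dark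
Reagents that add atoms: N-bromosuccinimide, O=C1CCC(=O)N1Br
Why: Electrophilic aromatic bromination of a ring activated by three alkoxy groups; each bromine lowers the reactivity, so two equivalents at low temperature should stop at the dibromide, and by symmetry any two positions give the same compound. Polar, dark conditions avoid radical bromination of the benzylic CH2 groups.

Step 3
Reactants: 4 1,3,5-tris(benzyloxy)-2,4-dibromobenzene
Product: 5 1,3,5-tris(benzyloxy)-2,4-dimethoxybenzene
Conditions: NaOMe (10 equiv), CuBr (30 mol%), MeOH/DMF, 110 °C, N2
Reagents that add atoms: sodium methoxide, C[O-].[Na+]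
Why: Ullmann-type copper-mediated exchange of aryl bromide for methoxide, the reaction used to make polymethoxyarenes from bromo phenol ethers; a monovalent copper methoxide inserts into each C–Br bond and reductive elimination forms C–OMe. Benzyl ethers are inert to methoxide.

Step 4
Reactants: 5 1,3,5-tris(benzyloxy)-2,4-dimethoxybenzene
Product: 6 1,3,5-tris(benzyloxy)-2-iodo-4,6-dimethoxybenzene
Conditions: NIS (1.1 equiv), CF3CO2H (cat.), MeCN, 0 °C to rt, dark
Reagents that add atoms: N-iodosuccinimide, O=C1CCC(=O)N1I
Why: Electrophilic aromatic iodination at the only unsubstituted position of a pentaalkoxybenzene, so no regioisomer can form. NIS with a trace of acid is mild enough not to oxidise the ring to a quinone.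

Step 5
Reactants: 6 1,3,5-tris(benzyloxy)-2-iodo-4,6-dimethoxybenzene; 7 1-(benzyloxy)-4-ethynylbenzene; 8 carbon monoxide
Product: 9 3-[4-(benzyloxy)phenyl]-1-[2,4,6-tris(benzyloxy)-3,5-dimethoxyphenyl]prop-2-yn-1-one
Conditions: 8 (5 bar), Pd(PPh3)4 (5 mol%), CuI (2 mol%), Et3N (3 equiv), THF, 50 °C, 7 added slowly, O2 excluded
Reagents that add atoms: none
Why: This is a carbonylative Sonogashira coupling, the three-component variant of the Sonogashira reaction established for aryl iodides, carbon monoxide and terminal alkynes. Zerovalent palladium inserts into the C–I bond of 6; 8 then coordinates and the aryl group migrates to it, which is favoured because the aryl group is electron-rich and because the acyl ligand moves the metal one atom away from the two flanking benzyloxy groups. The copper acetylide formed from 7, CuI and Et3N transfers the alkynyl group to the acyl palladium iodide, and reductive elimination releases 9 and returns zerovalent palladium, so C4a–C4 and C4–C3 are formed in one operation. No ring is closed and no stereocentre is created. The selectivity needed is carbonylative over direct coupling (which would give the diarylalkyne) and over oxidative dimerisation of 7: pressure of 8, a low copper loading, exclusion of oxygen and slow addition of 7 keep the acetylide concentration low so that insertion precedes transmetalation, and the di-ortho-substituted aryl palladium species is itself slow to transmetalate. Because 6 has a mirror plane through C–I and the para benzyloxy carbon, only one ynone can form. Benzyl and methyl ethers are inert here, and Et3N is too weak a nucleophile to add to the ynone.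

Step 6
Reactants: 9 3-[4-(benzyloxy)phenyl]-1-[2,4,6-tris(benzyloxy)-3,5-dimethoxyphenyl]prop-2-yn-1-one
Product: 10 5,7-bis(benzyloxy)-2-[4-(benzyloxy)phenyl]-3-iodo-6,8-dimethoxy-4H-chromen-4-one
Conditions: ICl (1.2 equiv), CH2Cl2, −78 °C; aq. Na2S2O3 work-up
Reagents that add atoms: iodine monochloride, ICl
Why: Electrophilic iodocyclisation of an ortho-alkoxyaryl ynone; iodonium adds at C3 because positive charge at C2 is stabilised by the 4-benzyloxyphenyl group, and one of the two equivalent ortho benzyloxy oxygens attacks C2 in the 6-endo-dig mode. Chloride then removes the benzyl group from the resulting oxonium ion as benzyl chloride, which makes the closure irreversible and leaves iodine at C3.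

Step 7
Reactants: 10 5,7-bis(benzyloxy)-2-[4-(benzyloxy)phenyl]-3-iodo-6,8-dimethoxy-4H-chromen-4-one
Product: 11 5,7-bis(benzyloxy)-2-[4-(benzyloxy)phenyl]-3,6,8-trimethoxy-4H-chromen-4-one
Conditions: MeOH (10 equiv), CuI (20 mol%), 3,4,7,8-tetramethyl-1,10-phenanthroline (40 mol%), Cs2CO3 (2 equiv), toluene, 90 °C, sealed tube
Reagents that add atoms: methanol, CO
Why: Ullmann-type copper-catalysed C–O coupling of an alkenyl iodide with an aliphatic alcohol; the phenanthroline-ligated copper methoxide inserts into the C3–I bond, helped by coordination to the C4 carbonyl, and reductive elimination gives C3–OMe. Carbonate as base keeps free methoxide low, which limits conjugate addition at C2 and opening of the pyranone.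

Step 8
Reactants: 11 5,7-bis(benzyloxy)-2-[4-(benzyloxy)phenyl]-3,6,8-trimethoxy-4H-chromen-4-one
Product: 12 5,7-dihydroxy-2-(4-hydroxyphenyl)-3,6,8-trimethoxy-4H-chromen-4-one
Conditions: H2 (1 atm), Pd/C (10 % palladium on carbon), THF/MeOH, rt
Reagents that add atoms: none
Why: Catalytic hydrogenolysis cleaves the three benzylic C–O bonds as toluene while the methyl ethers stay intact. The C2–C3 double bond is tetrasubstituted and part of a vinylogous ester, so it should survive if the reaction is stopped after three equivalents of hydrogen are taken up.

## Compound list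

1 | 3,5-bis(benzyloxy)phenol | Oc1cc(OCc2ccccc2)cc(OCc2ccccc2)c1 | starting material
2 | benzyl bromide | BrCc1ccccc1 | starting material
3 | 1,3,5-tris(benzyloxy)benzene | c1ccc(COc2cc(OCc3ccccc3)cc(OCc3ccccc3)c2)cc1 | intermediate
4 | 1,3,5-tris(benzyloxy)-2,4-dibromobenzene | Brc1c(OCc2ccccc2)cc(OCc2ccccc2)c(Br)c1OCc1ccccc1 | intermediate
5 | 1,3,5-tris(benzyloxy)-2,4-dimethoxybenzene | COc1c(OCc2ccccc2)cc(OCc2ccccc2)c(OC)c1OCc1ccccc1 | intermediate
6 | 1,3,5-tris(benzyloxy)-2-iodo-4,6-dimethoxybenzene | COc1c(OCc2ccccc2)c(OC)c(OCc2ccccc2)c(I)c1OCc1ccccc1 | intermediate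
7 | 1-(benzyloxy)-4-ethynylbenzene | C#Cc1ccc(OCc2ccccc2)cc1 | starting material
8 | carbon monoxide | [C-]#[O+] | starting material
9 | 3-[4-(benzyloxy)phenyl]-1-[2,4,6-tris(benzyloxy)-3,5-dimethoxyphenyl]prop-2-yn-1-one | O=C(C#Cc1ccc(OCc2ccccc2)cc1)c1c(OCc2ccccc2)c(OC)c(OCc2ccccc2)c(OC)c1OCc1ccccc1 | intermediate
10 | 5,7-bis(benzyloxy)-2-[4-(benzyloxy)phenyl]-3-iodo-6,8-dimethoxy-4H-chromen-4-one | COc1c(OCc2ccccc2)c(OC)c2oc(-c3ccc(OCc4ccccc4)cc3)c(I)c(=O)c2c1OCc1ccccc1 | intermediate
11 | 5,7-bis(benzyloxy)-2-[4-(benzyloxy)phenyl]-3,6,8-trimethoxy-4H-chromen-4-one | COc1c(OCc2ccccc2)c(OC)c2oc(-c3ccc(OCc4ccccc4)cc3)c(OC)c(=O)c2c1OCc1ccccc1 | intermediate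
12 | 5,7-dihydroxy-2-(4-hydroxyphenyl)-3,6,8-trimethoxy-4H-chromen-4-one | COc1c(O)c(OC)c2oc(-c3ccc(O)cc3)c(OC)c(=O)c2c1O | target

## Step count and least certain steps

Total: 8 steps. Longest linear sequence: 8 steps (1 to 12 through 3, 4, 5, 6, 9, 10, 11); 7 and 8 enter at step 5 as purchased materials.

**Step 5 (key step).** The most likely failures are direct coupling without uptake of 8, slow oxidative addition at the shielded C–I bond under a CO atmosphere, and oxidative dimerisation of 7. The fallback builds the ynone by 1,2-addition and oxidation, with C4 coming from DMF instead of 8. Setting out from 6, iodine–magnesium exchange with i-PrMgCl·LiCl (THF, 0 °C to rt) would give chloro[2,4,6-tris(benzyloxy)-3,5-dimethoxyphenyl]magnesium F1. F1 is formylated with DMF and worked up with water to 2,4,6-tris(benzyloxy)-3,5-dimethoxybenzaldehyde F2. Lithium [4-(benzyloxy)phenyl]ethynide F3, made from 7 and n-BuLi (THF, −78 °C), should add to F2 to give, after a water quench, racemic 3-[4-(benzyloxy)phenyl]-1-[2,4,6-tris(benzyloxy)-3,5-dimethoxyphenyl]prop-2-yn-1-ol F4. MnO2 in CH2Cl2 would oxidise F4 to 9, where the route is rejoined.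

**Step 7.** The risks are reductive loss of iodine (a copper methoxide can act as a hydride donor) and conjugate addition of methoxide at C2 with opening of ring C. The fallback replaces the C–O coupling by metalation, borylation, oxidation and O-methylation. Setting out from 10, iodine–magnesium exchange with i-PrMgCl·LiCl (THF, −40 °C) would give chloro{5,7-bis(benzyloxy)-2-[4-(benzyloxy)phenyl]-6,8-dimethoxy-4-oxo-4H-chromen-3-yl}magnesium F5. B(OMe)3 converts F5 into the dimethyl boronate F6, which is oxidised in the same flask with 30 % aqueous H2O2 (pH 7 phosphate buffer, THF, 0 °C to rt) to 5,7-bis(benzyloxy)-2-[4-(benzyloxy)phenyl]-3-hydroxy-6,8-dimethoxy-4H-chromen-4-one F7, the same flavonol as A3. F7 has a single free hydroxyl, so MeI and K2CO3 in acetone should give 11.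

**Step 3.** The second substitution may stall at the hindered position, and bromine may be replaced by hydrogen through hydride transfer from methoxide on copper. The fallback uses hydroxide, which has no such hydrogen, and a different metal. Setting out from 4, palladium-catalysed hydroxylation (Pd2(dba)3, t-BuXPhos, KOH, 1,4-dioxane/H2O, 100 °C, argon) would give 2,4,6-tris(benzyloxy)benzene-1,3-diol F8. F8 is methylated without exposure to air (MeI, K2CO3, DMF) to give 5.

**Step 6.** ICl may add across the triple bond without ring closure, because the flanked benzyloxy oxygen is a weak nucleophile, or may iodinate ring B. The fallback separates ring closure from iodination. Setting out from 9, BCl3 (1 equiv, CH2Cl2, −78 °C, then water) should remove one benzyl group next to the ketone through the boron chelate, giving 3-[4-(benzyloxy)phenyl]-1-[2,4-bis(benzyloxy)-6-hydroxy-3,5-dimethoxyphenyl]prop-2-yn-1-one F9. Catalytic 4-(dimethylamino)pyridine in DMF should close F9 in the 6-endo mode to 5,7-bis(benzyloxy)-2-[4-(benzyloxy)phenyl]-6,8-dimethoxy-4H-chromen-4-one F10. Deprotonation at C3 with LiN(i-Pr)2 (THF, −78 °C) gives the 3-lithio flavone F11, and I2 converts F11 into 10.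

## Further compounds

F1 | step 5 | chloro[2,4,6-tris(benzyloxy)-3,5-dimethoxyphenyl]magnesium | Cl[Mg]c1c(OCc2ccccc2)c(OC)c(OCc2ccccc2)c(OC)c1OCc1ccccc1
F2 | step 5 | 2,4,6-tris(benzyloxy)-3,5-dimethoxybenzaldehyde | O=Cc1c(OCc2ccccc2)c(OC)c(OCc2ccccc2)c(OC)c1OCc1ccccc1
F3 | step 5 | lithium [4-(benzyloxy)phenyl]ethynide | [Li]C#Cc1ccc(OCc2ccccc2)cc1
F4 | step 5 | rac-3-[4-(benzyloxy)phenyl]-1-[2,4,6-tris(benzyloxy)-3,5-dimethoxyphenyl]prop-2-yn-1-ol | OC(C#Cc1ccc(OCc2ccccc2)cc1)c1c(OCc2ccccc2)c(OC)c(OCc2ccccc2)c(OC)c1OCc1ccccc1
F5 | step 7 | chloro{5,7-bis(benzyloxy)-2-[4-(benzyloxy)phenyl]-6,8-dimethoxy-4-oxo-4H-chromen-3-yl}magnesium | COc1c(OCc2ccccc2)c(OC)c2oc(-c3ccc(OCc4ccccc4)cc3)c([Mg]Cl)c(=O)c2c1OCc1ccccc1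
F6 | step 7 | dimethyl {5,7-bis(benzyloxy)-2-[4-(benzyloxy)phenyl]-6,8-dimethoxy-4-oxo-4H-chromen-3-yl}boronate | COc1c(OCc2ccccc2)c(OC)c2oc(-c3ccc(OCc4ccccc4)cc3)c(B(OC)OC)c(=O)c2c1OCc1ccccc1
F7 | step 7 | 5,7-bis(benzyloxy)-2-[4-(benzyloxy)phenyl]-3-hydroxy-6,8-dimethoxy-4H-chromen-4-one | COc1c(OCc2ccccc2)c(OC)c2oc(-c3ccc(OCc4ccccc4)cc3)c(O)c(=O)c2c1OCc1ccccc1
F8 | step 3 | 2,4,6-tris(benzyloxy)benzene-1,3-diol | Oc1c(OCc2ccccc2)cc(OCc2ccccc2)c(O)c1OCc1ccccc1
F9 | step 6 | 3-[4-(benzyloxy)phenyl]-1-[2,4-bis(benzyloxy)-6-hydroxy-3,5-dimethoxyphenyl]prop-2-yn-1-one | O=C(C#Cc1ccc(OCc2ccccc2)cc1)c1c(O)c(OC)c(OCc2ccccc2)c(OC)c1OCc1ccccc1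
F10 | step 6 | 5,7-bis(benzyloxy)-2-[4-(benzyloxy)phenyl]-6,8-dimethoxy-4H-chromen-4-one | COc1c(OCc2ccccc2)c(OC)c2oc(-c3ccc(OCc4ccccc4)cc3)cc(=O)c2c1OCc1ccccc1
F11 | step 6 | {5,7-bis(benzyloxy)-2-[4-(benzyloxy)phenyl]-6,8-dimethoxy-4-oxo-4H-chromen-3-yl}lithium | COc1c(OCc2ccccc2)c(OC)c2oc(-c3ccc(OCc4ccccc4)cc3)c([Li])c(=O)c2c1OCc1ccccc1
A1 | alternative 1 | 2-[4-(benzyloxy)phenyl]-5,8-dihydroxy-3,6-dimethoxy-7-(propan-2-yloxy)-4H-chromen-4-one | COc1c(OC(C)C)c(O)c2oc(-c3ccc(OCc4ccccc4)cc3)c(OC)c(=O)c2c1O
A2 | alternative 1 | rac-4-{6-[4-(benzyloxy)phenyl]-5-methoxy-4-oxo-4H-pyran-3-yl}-4-hydroxy-3-methoxy-2-(propan-2-yloxy)cyclobut-2-en-1-one | COC1=C(OC(C)C)C(=O)C1(O)c1coc(-c2ccc(OCc3ccccc3)cc2)c(OC)c1=O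
A3 | alternative 2 | 5,7-bis(benzyloxy)-2-[4-(benzyloxy)phenyl]-3-hydroxy-6,8-dimethoxy-4H-chromen-4-one | COc1c(OCc2ccccc2)c(OC)c2oc(-c3ccc(OCc4ccccc4)cc3)c(O)c(=O)c2c1OCc1ccccc1
A4 | alternative 2 | rac-(2R)-4,6-bis(benzyloxy)-2-bromo-2-{(S)-[4-(benzyloxy)phenyl](bromo)methyl}-5,7-dimethoxy-1-benzofuran-3(2H)-one (anti adduct, one enantiomer drawn) | COc1c(OCc2ccccc2)c(OC)c2O[C@](Br)([C@@H](Br)c3ccc(OCc4ccccc4)cc3)C(=O)c2c1OCc1ccccc1
A5 | alternative 2 | (2Z)-4,6-bis(benzyloxy)-2-[4-(benzyloxy)benzylidene]-5,7-dimethoxy-1-benzofuran-3(2H)-one | COc1c(OCc2ccccc2)c(OC)c2O/C(=C\c3ccc(OCc4ccccc4)cc3)C(=O)c2c1OCc1ccccc1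
A6 | alternative 3 | 2-[4-(benzyloxy)phenyl]-5,7-dihydroxy-3,6,8-trimethoxy-4H-chromen-4-one | COc1c(O)c(OC)c2oc(-c3ccc(OCc4ccccc4)cc3)c(OC)c(=O)c2c1O
A7 | alternative 3 | 2,4-dimethoxybenzene-1,3,5-triol | COc1c(O)cc(O)c(OC)c1O
A8 | alternative 3 | rac-ethyl 3-[4-(benzyloxy)phenyl]-2-methoxy-3-oxopropanoate | CCOC(=O)C(OC)C(=O)c1ccc(OCc2ccccc2)cc1
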